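## Retrosynthetic overview

1. The last bond made is the benzylic ester C–O bond. The ring A carboxylate (haematommic acid) displaces a ring B benzylic bromide by SN2. All ring B protecting groups are allyl and are removed together in one final palladium step.
2. The ring B bromide comes from opening the lactone of 5,7-dihydroxy-6-methylphthalide. The phthalide comes from aromatisation and lactonisation of a 6-(silyloxymethyl)-3-methyl-2,4-dioxocyclohexane-1-carboxylate.
3. Key C–C disconnection: that dione comes from an intermolecular Michael addition of dimethyl malonate to (E)-6-silyloxyhex-4-en-3-one (C1–C6 bond), followed by an intramolecular Claisen closure (C2–C3 bond).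
4. Ring A follows the same logic: Michael addition of methyl acetoacetate to methyl crotonate, Claisen closure, aromatisation, C3 formylation, ester cleavage.
5. Ring order: the ring B carbocycle forms in step 3 and its temporary lactone ring in step 4. The ring A carbocycle forms in step 8 on a parallel branch. The two halves are joined in step 12.

Assumption: the target SMILES holds no stereocentre and no stereogenic double bond, so the compound is achiral and there is no enantiomer to control. The sp3 centres of 6–8 and 18–20 form as racemic diastereomer/tautomer mixtures and vanish on aromatisation.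

## Route

Step 1
Reactants: 1 allyl alcohol (prop-2-en-1-ol)
Product: 2 allyl tert-butyldimethylsilyl ether
Conditions: TBSCl (1.05 equiv), imidazole (1.5 equiv), CH2Cl2, 0 °C to rt, 3 h
Reagents that add atoms: tert-butyldimethylsilyl chloride, CC(C)(C)[Si](C)(C)Cl
Why: Imidazole-promoted silylation of a primary alcohol gives a base-stable, acid-labile mask for the oxygen that becomes the benzylic oxygen of ring B.

Step 2
Reactants: 2 allyl tert-butyldimethylsilyl ether; 3 pent-1-en-3-one (ethyl vinyl ketone, 2 equiv)
Product: 4 (E)-6-(tert-butyldimethylsilyloxy)hex-4-en-3-one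
Conditions: second-generation Hoveyda–Grubbs catalyst RuCl2(SIMes)(=CH-C6H4-2-OiPr) (2 mol %), CH2Cl2, 40 °C, 8 h
Reagents that add atoms: none
Why: Olefin cross-metathesis between an unhindered allyl ether and an electron-poor vinyl ketone is selective for the cross product, is driven by loss of ethene and gives the E-enone under thermodynamic control.

Step 3
Reactants: 4 (E)-6-(tert-butyldimethylsilyloxy)hex-4-en-3-one; 5 dimethyl malonate (1.1 equiv)
Product: 7 methyl 6-[(tert-butyldimethylsilyloxy)methyl]-3-methyl-2,4-dioxocyclohexane-1-carboxylate (racemic diastereomer/tautomer mixture), via Michael adduct 6 (not isolated)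
Conditions: NaOMe (0.1 equiv), MeOH, 0 °C to rt, 3 h; then NaOMe (1.1 equiv), reflux, 4 h; cold 1 M HCl to pH 3–4
Reagents that add atoms: none
Why: In the key step an intermolecular Michael addition of the malonate anion to the enone forges the C1–C6 bond of ring B with the oxygenated side-chain carbon already in place, after which the ethyl-ketone enolate of 6 closes the ring by an intramolecular Claisen (Dieckmann-type) condensation pulled forward by the stabilised 1,3-dione enolate, and the new sp3 centres do not matter because step 4 erases them.

Step 4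
Reactants: 7 methyl 6-[(tert-butyldimethylsilyloxy)methyl]-3-methyl-2,4-dioxocyclohexane-1-carboxylate
Product: 11 5,7-dihydroxy-6-methylphthalide (5,7-dihydroxy-6-methylisobenzofuran-1(3H)-one), via bromodione 8 (not isolated), via silyl ether resorcylate 9 (not isolated), via hydroxymethyl resorcylate 10 (not isolated)
Conditions: Br2 (1.0 equiv), DMF, 0 °C, 1 h, then 80 °C, 16 h; then 2 M aq HCl, 60 °C, 2 h
Reagents that add atoms: none
Why: In this bromination–dehydrobromination aromatisation of a cyclohexane-1,3-dione, bromine enters at C3, HBr shuttles it to a carbon from which HBr can be lost, tautomerisation gives the resorcylate, and acid then strips the silyl group so that the benzylic alcohol lactonises onto the neighbouring methyl ester, the crystalline phthalide being the sink into which all partly deprotected species converge.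

Step 5
Reactants: 11 5,7-dihydroxy-6-methylphthalide
Product: 12 5,7-bis(allyloxy)-6-methylphthalide
Conditions: allyl bromide (2.5 equiv), K2CO3 (3 equiv), DMF, 50 °C, 6 h
Reagents that add atoms: allyl bromide, C=CCBr
Why: Williamson etherification of both phenoxides proceeds cleanly because the lactone is inert to carbonate, and the allyl groups can later be removed without acid, base or hydrogen.

Step 6
Reactants: 12 5,7-bis(allyloxy)-6-methylphthalide
Product: 14 allyl 2,4-bis(allyloxy)-6-(hydroxymethyl)-3-methylbenzoate, via sodium carboxylate 13 (not isolated)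
Conditions: NaOH (1.05 equiv), THF/H2O, 65 °C, 4 h; evaporate, toluene azeotrope; allyl bromide (1.3 equiv), DMF, rt, 12 h
Reagents that add atoms: sodium hydroxide, [Na+].[OH-]; allyl bromide, C=CCBr
Why: Saponification of the exposed planar lactone carbonyl gives the hydroxy carboxylate, and its SN2 O-alkylation in DMF with no excess base gives the open hydroxy ester faster than it can relactonise.

Step 7
Reactants: 14 allyl 2,4-bis(allyloxy)-6-(hydroxymethyl)-3-methylbenzoate
Product: 15 allyl 2,4-bis(allyloxy)-6-(bromomethyl)-3-methylbenzoate
Conditions: CBr4 (1.3 equiv), PPh3 (1.3 equiv), CH2Cl2, 0 °C, 30 min; short silica plug, used at once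
Reagents that add atoms: carbon tetrabromide, BrC(Br)(Br)Br
Why: The Appel reaction converts the primary benzylic alcohol into the bromide under neutral, cold conditions that give no alkoxide and so do not trigger return to the phthalide.

Step 8
Reactants: 16 methyl acetoacetate; 17 methyl (E)-crotonate
Product: 19 methyl 6-methyl-2,4-dioxocyclohexane-1-carboxylate (racemic diastereomer/tautomer mixture), via Michael adduct 18 (not isolated)
Conditions: NaOMe (1.05 equiv), MeOH, reflux, 5 h; cold 2 M HCl
Reagents that add atoms: none
Why: Intermolecular Michael addition of the acetoacetate anion to the crotonate is followed by an intramolecular Claisen condensation of the methyl-ketone enolate onto the distal ester, and formation of the 1,3-dione enolate makes the sequence irreversible.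

Step 9
Reactants: 19 methyl 6-methyl-2,4-dioxocyclohexane-1-carboxylate
Product: 21 methyl orsellinate (methyl 2,4-dihydroxy-6-methylbenzoate), via bromodione 20 (not isolated)
Conditions: Br2 (1.0 equiv), DMF, 0 °C, 1 h, then 80 °C, 16 h
Reagents that add atoms: none
Why: Bromination–dehydrobromination with exactly one equivalent of bromine removes two hydrogens from the dihydroresorcylate, and enolisation to the arene makes the loss of HBr irreversible.

Step 10
Reactants: 21 methyl orsellinate
Product: 23 methyl haematommate (methyl 3-formyl-2,4-dihydroxy-6-methylbenzoate), via chloro ether 22 (not isolated)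
Conditions: Cl2CHOMe (1.2 equiv), TiCl4 (3 equiv), CH2Cl2, −10 °C to rt, 2 h; then 1 M aq HCl, 0 °C to rt; minor 5-formyl isomer removed by crystallisation
Reagents that add atoms: dichloromethyl methyl ether, COC(Cl)Cl; water, O
Why: In the Rieche formylation, titanium bound to the phenolic oxygens delivers the electrophile to C3, the carbon ortho to both hydroxyls, and hydrolysis of the chloro ether gives the doubly hydrogen-bonded aldehyde as the major isomer.

Step 11
Reactants: 23 methyl haematommate
Product: 24 haematommic acid (3-formyl-2,4-dihydroxy-6-methylbenzoic acid)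
Conditions: conc. H2SO4, 0 °C to rt, 1–2 h; poured onto ice, filtered, dried cold
Reagents that add atoms: water, O
Why: Di-ortho-substituted electron-rich benzoates undergo unimolecular acyl–oxygen fission in concentrated H2SO4 (AAC1 ester hydrolysis) and give the acid on the ice quench, which avoids the hot alkali that would decarboxylate a β-resorcylic acid, while the chelated formyl group deactivates the ring towards sulfonation.

Step 12
Reactants: 24 haematommic acid; 15 allyl 2,4-bis(allyloxy)-6-(bromomethyl)-3-methylbenzoate
Product: 26 allyl 2,4-bis(allyloxy)-6-{[(3-formyl-2,4-dihydroxy-6-methylbenzoyl)oxy]methyl}-3-methylbenzoate, via potassium haematommate 25 (not isolated)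
Conditions: 24, KHCO3 (1.1 equiv), DMF, rt, 30 min; then 15 (1.0 equiv), rt, 16 h
Reagents that add atoms: none
Why: Hydrogencarbonate deprotonates only the carboxylic acid and not the chelated phenols, so SN2 alkylation of the carboxylate by the benzylic bromide forms the hindered ester at the unhindered alkyl carbon.

Step 13
Reactants: 26 allyl 2,4-bis(allyloxy)-6-{[(3-formyl-2,4-dihydroxy-6-methylbenzoyl)oxy]methyl}-3-methylbenzoate
Product: 27 alectorialic acid (6-{[(3-formyl-2,4-dihydroxy-6-methylbenzoyl)oxy]methyl}-2,4-dihydroxy-3-methylbenzoic acid)
Conditions: Pd(PPh3)4 (10 mol %), p-TolSO2Na (4 equiv), THF/MeOH 4:1, rt, 2 h; cold 0.5 M HCl, EtOAc; crystallisation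
Reagents that add atoms: none
Why: In this Tsuji–Trost-type deallylation, zerovalent palladium ionises only the three O-allyl groups to π-allyl complexes that the soft sulfinate captures irreversibly, under near-neutral conditions that leave the aldehyde, the free phenols and the non-allylic benzylic ester untouched.

## Compound list

1 | allyl alcohol | C=CCO | starting material
2 | allyl tert-butyldimethylsilyl ether | C=CCO[Si](C)(C)C(C)(C)C | intermediate
3 | pent-1-en-3-one | C=CC(=O)CC | starting material
4 | (E)-6-(tert-butyldimethylsilyloxy)hex-4-en-3-one | CCC(=O)/C=C/CO[Si](C)(C)C(C)(C)C | intermediate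
5 | dimethyl malonate | COC(=O)CC(=O)OC | starting material
6 | dimethyl 2-[1-(tert-butyldimethylsilyloxy)-4-oxohexan-2-yl]propanedioate (racemic) | CCC(=O)CC(CO[Si](C)(C)C(C)(C)C)C(C(=O)OC)C(=O)OC | intermediate
7 | methyl 6-[(tert-butyldimethylsilyloxy)methyl]-3-methyl-2,4-dioxocyclohexane-1-carboxylate (racemic mixture) | COC(=O)C1C(CO[Si](C)(C)C(C)(C)C)CC(=O)C(C)C1=O | intermediate
8 | methyl 3-bromo-6-[(tert-butyldimethylsilyloxy)methyl]-3-methyl-2,4-dioxocyclohexane-1-carboxylate (racemic mixture) | COC(=O)C1C(CO[Si](C)(C)C(C)(C)C)CC(=O)C(C)(Br)C1=O | intermediate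
9 | methyl 6-[(tert-butyldimethylsilyloxy)methyl]-2,4-dihydroxy-3-methylbenzoate | COC(=O)c1c(CO[Si](C)(C)C(C)(C)C)cc(O)c(C)c1O | intermediate
10 | methyl 2,4-dihydroxy-6-(hydroxymethyl)-3-methylbenzoate | COC(=O)c1c(CO)cc(O)c(C)c1O | intermediate
11 | 5,7-dihydroxy-6-methylphthalide | O=C1OCc2cc(O)c(C)c(O)c21 | intermediate
12 | 5,7-bis(allyloxy)-6-methylphthalide | O=C1OCc2cc(OCC=C)c(C)c(OCC=C)c21 | intermediate
13 | sodium 2,4-bis(allyloxy)-6-(hydroxymethyl)-3-methylbenzoate | [Na+].[O-]C(=O)c1c(CO)cc(OCC=C)c(C)c1OCC=C | intermediate
14 | allyl 2,4-bis(allyloxy)-6-(hydroxymethyl)-3-methylbenzoate | C=CCOC(=O)c1c(CO)cc(OCC=C)c(C)c1OCC=C | intermediate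
15 | allyl 2,4-bis(allyloxy)-6-(bromomethyl)-3-methylbenzoate | C=CCOC(=O)c1c(CBr)cc(OCC=C)c(C)c1OCC=C | intermediate
16 | methyl acetoacetate | COC(=O)CC(C)=O | starting material
17 | methyl (E)-crotonate | C/C=C/C(=O)OC | starting material
18 | dimethyl 2-acetyl-3-methylpentanedioate (racemic mixture) | COC(=O)CC(C)C(C(C)=O)C(=O)OC | intermediate
19 | methyl 6-methyl-2,4-dioxocyclohexane-1-carboxylate (racemic mixture) | COC(=O)C1C(C)CC(=O)CC1=O | intermediate
20 | methyl 3-bromo-6-methyl-2,4-dioxocyclohexane-1-carboxylate (racemic mixture) | COC(=O)C1C(C)CC(=O)C(Br)C1=O | intermediate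
21 | methyl orsellinate | COC(=O)c1c(C)cc(O)cc1O | intermediate
22 | methyl 3-[chloro(methoxy)methyl]-2,4-dihydroxy-6-methylbenzoate (racemic) | COC(=O)c1c(C)cc(O)c(C(Cl)OC)c1O | intermediate
23 | methyl haematommate | COC(=O)c1c(C)cc(O)c(C=O)c1O | intermediate
24 | haematommic acid | Cc1cc(O)c(C=O)c(O)c1C(=O)O | intermediate
25 | potassium haematommate | [K+].[O-]C(=O)c1c(C)cc(O)c(C=O)c1O | intermediate
26 | allyl 2,4-bis(allyloxy)-6-{[(3-formyl-2,4-dihydroxy-6-methylbenzoyl)oxy]methyl}-3-methylbenzoate | Cc1cc(O)c(C=O)c(O)c1C(=O)OCc1cc(OCC=C)c(C)c(OCC=C)c1C(=O)OCC=C | intermediate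
27 | alectorialic acid (achiral) | Cc1cc(O)c(C=O)c(O)c1C(=O)OCc1cc(O)c(C)c(O)c1C(=O)O | target

## Step count and risk

Total step count: 13.
Longest linear sequence: 9 steps (steps 1–7, 12 and 13). The ring A branch (steps 8–11) runs in parallel.

### Steps most likely to fail

**Step 4 (aromatisation of the 3-methyl dione).** Bromine first lands on the quaternary-forming C3 and must migrate before HBr can be lost, and over-bromination of the electron-rich product is possible.
The fallback sets out from 7 and comes back at 11.
- Halogenation is replaced by oxidation through sulfonation. Treatment with Ac2O and conc. H2SO4 (0 to 50 °C) enol-acetylates the dione, sulfonates alpha to a carbonyl and expels SO2.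
- The silyl ether is acetolysed at the same time, giving methyl 2,4-diacetoxy-6-(acetoxymethyl)-3-methylbenzoate F1.
- HCl in MeOH at reflux then removes the three acetates, and the freed benzylic alcohol lactonises to 11.

**Step 7 (benzylic bromide next to an ester).** Both 14 and 15 can fall back to phthalide 12 through participation of the neighbouring ester.
The fallback sets out from 14 (together with 24) and comes back at 26.
- A Mitsunobu esterification (PPh3, DIAD, THF, 0 °C) joins the two halves directly, so no benzylic halide is ever made or stored.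
- The carboxylic acid is engaged well ahead of the chelated phenols.
- 15 and 25 are bypassed, and this path makes no new compound F0.

**Step 11 (cleavage of the hindered methyl ester to a decarboxylation-prone acid).** The fallback sets out from 17 and comes back at 24, and it avoids any ester hydrolysis by carrying a benzyl ester from the start.
- Methyl crotonate 17 and commercial benzyl acetoacetate (KOtBu, THF, reflux) give the Michael adduct 1-benzyl 5-methyl 2-acetyl-3-methylpentanedioate F2, which closes to benzyl 6-methyl-2,4-dioxocyclohexane-1-carboxylate F3.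
- Br2 in DMF as in step 9 gives benzyl 3-bromo-6-methyl-2,4-dioxocyclohexane-1-carboxylate F4, which aromatises to benzyl orsellinate F5.
- Rieche formylation at −20 °C gives benzyl 3-[chloro(methoxy)methyl]-2,4-dihydroxy-6-methylbenzoate F6, which hydrolyses to benzyl haematommate F7.
- Hydrogenolysis (H2, 1 atm, 10% Pd/C, EtOAc, rt, stopped after one equivalent) frees 24. The doubly chelated aldehyde is reduced much more slowly than the benzyl ester is cleaved.

## Further compounds

F1 | step 4 | methyl 2,4-diacetoxy-6-(acetoxymethyl)-3-methylbenzoate | COC(=O)c1c(COC(C)=O)cc(OC(C)=O)c(C)c1OC(C)=O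
F0 | step 7 | none | none
F2 | step 11 | 1-benzyl 5-methyl 2-acetyl-3-methylpentanedioate (racemic mixture) | COC(=O)CC(C)C(C(C)=O)C(=O)OCc1ccccc1
F3 | step 11 | benzyl 6-methyl-2,4-dioxocyclohexane-1-carboxylate (racemic mixture) | O=C(OCc1ccccc1)C1C(C)CC(=O)CC1=O
F4 | step 11 | benzyl 3-bromo-6-methyl-2,4-dioxocyclohexane-1-carboxylate (racemic mixture) | O=C(OCc1ccccc1)C1C(C)CC(=O)C(Br)C1=O
F5 | step 11 | benzyl orsellinate | Cc1cc(O)cc(O)c1C(=O)OCc1ccccc1
F6 | step 11 | benzyl 3-[chloro(methoxy)methyl]-2,4-dihydroxy-6-methylbenzoate (racemic) | COC(Cl)c1c(O)cc(C)c(C(=O)OCc2ccccc2)c1O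
F7 | step 11 | benzyl haematommate | Cc1cc(O)c(C=O)c(O)c1C(=O)OCc1ccccc1
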